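**Plan**
- Retrosynthesis: the four O–benzyl bonds are cut last. Ring A is then cut at C5–C6, C7–C8 and C8–C8a into a pyranonyl(benzyloxy)carbene complex of zerovalent chromium, methoxyacetylene and one CO ligand.
- The carbene complex is cut at the chromium–acyl carbon bond (acid chloride plus Na2Cr(CO)5). Ring C is cut at C2–C3 and O1–C8a into an aroyl chloride (ring B with C2) and an aminomethylene β-keto ester (C3, C4, C4a, C8a and the future C5).
- Forward: ring B is bought, ring C is closed first (steps 1–3), its ester carbon is turned into the carbene carbon (steps 4–7), ring A is closed last (step 9), and hydrogenolysis ends the route.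
- Enabling feature: in ring A the oxygens on C5 and C8 are para, with C6–H and C7–OMe on one flank and the ring-C atoms C4a and C8a on the other. This is the 4-alkoxyphenol that an alkoxycarbene carbon (C5), an alkyne (C6, C7) and CO (C8) give when they close onto the C4a=C8a bond. C8–OH is then the only free hydroxyl and the only site acetylated.
- Stereochemistry: the target has no stereocentre; the only selectivity to secure is the orientation of the alkyne (OMe beside the CO-derived carbon).

Key step: step 9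

Remark: the β-keto ester, the amide acetal, 3,4-bis(benzyloxy)benzoic acid, Cr(CO)6 and the chloroacetal are taken as commercial; the alkene geometry of the enaminone is immaterial because it is lost on ring closure.

**Step 1**
Reactants: 1 methyl 4-(benzyloxy)-3-oxobutanoate; 2 N,N-dimethylformamide dimethyl acetal
Product: 3 methyl 4-(benzyloxy)-2-[(dimethylamino)methylidene]-3-oxobutanoate
Conditions: 2 (1.2 equiv), toluene, rt
Reagents that add atoms: none
Why: Enaminone formation by condensation of the amide acetal with the doubly activated C2 methylene of the β-keto ester is fast at room temperature and leaves the benzyloxymethyl ketone side untouched.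

**Step 2**
Reactants: 4 3,4-bis(benzyloxy)benzoic acid
Product: 5 3,4-bis(benzyloxy)benzoyl chloride
Conditions: (COCl)2, DMF (cat.), CH2Cl2, 0 °C → rt
Reagents that add atoms: oxalyl chloride, O=C(Cl)C(=O)Cl
Why: Acid chloride formation with oxalyl chloride under DMF (Vilsmeier-type) catalysis is compatible with aryl benzyl ethers.

**Step 3**
Reactants: 3 methyl 4-(benzyloxy)-2-[(dimethylamino)methylidene]-3-oxobutanoate; 5 3,4-bis(benzyloxy)benzoyl chloride
Product: 7 methyl 5-(benzyloxy)-6-[3,4-bis(benzyloxy)phenyl]-4-oxo-4H-pyran-3-carboxylate, via triketone 6 (not isolated)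
Conditions: 3, LiN(SiMe3)2 (2.5 equiv), THF, −78 °C; then 5; then 2 M aq. HCl, rt
Reagents that add atoms: none
Why: A crossed Claisen-type C-acylation of the lithium enolate at the benzyloxy-bearing carbon gives triketone 6, and on acidification its enol oxygen adds to the aminomethylene carbon and expels dimethylamine (addition–elimination), the established way to close 4-oxo-4H-pyran-3-carboxylates.

**Step 4**
Reactants: 7 methyl 5-(benzyloxy)-6-[3,4-bis(benzyloxy)phenyl]-4-oxo-4H-pyran-3-carboxylate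
Product: 8 5-(benzyloxy)-6-[3,4-bis(benzyloxy)phenyl]-4-oxo-4H-pyran-3-carboxylic acid
Conditions: Me3SnOH (4 equiv), 1,2-dichloroethane, 75 °C; then cold 1 M aq. HCl
Reagents that add atoms: trimethyltin hydroxide, C[Sn](C)(C)O
Why: Me3SnOH ester hydrolysis runs under nearly neutral conditions, which should spare the nucleophile-sensitive CH next to the ring oxygen and the benzyl ethers where aqueous alkali or hot mineral acid would not.

**Step 5**
Reactants: 8 5-(benzyloxy)-6-[3,4-bis(benzyloxy)phenyl]-4-oxo-4H-pyran-3-carboxylic acid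
Product: 9 5-(benzyloxy)-6-[3,4-bis(benzyloxy)phenyl]-4-oxo-4H-pyran-3-carbonyl chloride
Conditions: (COCl)2 (1.5 equiv), DMF (cat.), CH2Cl2, 0 °C → rt; evaporate
Reagents that add atoms: oxalyl chloride, O=C(Cl)C(=O)Cl
Why: Acid chloride formation with oxalyl chloride and catalytic DMF is routine for 4-oxopyran- and chromone-3-carboxylic acids, and the crude chloride is used at once.

**Step 6**
Reactants: 9 5-(benzyloxy)-6-[3,4-bis(benzyloxy)phenyl]-4-oxo-4H-pyran-3-carbonyl chloride; 10 chromium hexacarbonyl, Cr(CO)6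
Product: 13 tetramethylammonium pentacarbonyl{[5-(benzyloxy)-6-[3,4-bis(benzyloxy)phenyl]-4-oxo-4H-pyran-3-yl]carbonyl}chromate, via disodium pentacarbonylchromate 11 (not isolated), via sodium acylchromate 12 (not isolated)
Conditions: 10, NaC10H8 (sodium naphthalenide, 2 equiv), THF, −78 °C; then 9, −78 → 0 °C; then Me4NBr, H2O, 0 °C
Reagents that add atoms: tetramethylammonium bromide, C[N+](C)(C)C.[Br-]
Why: Nucleophilic acyl substitution of the acid chloride by the pentacarbonylchromate dianion gives the acylchromate directly, a known alternative to the organolithium route that the electrophilic pyranone could not survive, and cation exchange gives a storable salt.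

**Step 7**
Reactants: 13 tetramethylammonium pentacarbonyl{[5-(benzyloxy)-6-[3,4-bis(benzyloxy)phenyl]-4-oxo-4H-pyran-3-yl]carbonyl}chromate
Product: 15 pentacarbonyl{(benzyloxy)[5-(benzyloxy)-6-[3,4-bis(benzyloxy)phenyl]-4-oxo-4H-pyran-3-yl]methylidene}chromium, via acetoxycarbene complex 14 (not isolated)
Conditions: AcBr (1.05 equiv), CH2Cl2, −40 °C; then BnOH (1.5 equiv), −40 → 0 °C
Reagents that add atoms: benzyl alcohol, OCc1ccccc1
Why: O-Acetylation of the acylate gives a reactive acyloxycarbene complex in which benzyl alcohol displaces acetate at the carbene carbon (addition–elimination), the standard access to alkoxycarbene complexes of alcohols other than methanol.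

**Step 8**
Reactants: 16 chloroacetaldehyde dimethyl acetal
Product: 18 methoxyacetylene, via sodium methoxyacetylide 17 (not isolated)
Conditions: NaNH2 (3 equiv), liquid NH3, −33 °C; then cold satd aq. NaCl, −20 °C; distil into cold THF
Reagents that add atoms: none
Why: Base-induced 1,2-elimination of methanol and then of HCl with NaNH2 gives the alkyne, held as its sodium acetylide until the aqueous quench, which is the classical preparation of 1-alkoxyacetylenes from chloroacetals.

**Step 9**
Reactants: 15 pentacarbonyl{(benzyloxy)[5-(benzyloxy)-6-[3,4-bis(benzyloxy)phenyl]-4-oxo-4H-pyran-3-yl]methylidene}chromium; 18 methoxyacetylene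
Product: 20 3,5-bis(benzyloxy)-2-[3,4-bis(benzyloxy)phenyl]-7-methoxy-4-oxo-4H-chromen-8-yl acetate, via 8-hydroxychromenone 19 (not isolated)
Conditions: 18 (3 equiv), Ac2O (2 equiv), Et3N (2 equiv), THF, 55 °C, sealed tube; then air, rt
Reagents that add atoms: acetic anhydride, CC(=O)OC(C)=O
Why: Proposed new method: loss of one CO from 15 opens a site at which methoxyacetylene inserts into the chromium–carbene bond, its nucleophilic CH terminus bonding to the carbene carbon (C5–C6), after which CO inserts at the new methoxy-bearing carbene carbon (C7–C8) to give a chromium-bound vinylketene that cyclises onto the pyranone CH (C8–C8a) and tautomerises to phenol 19, acetylated as it forms. The closest known reaction is the Dötz benzannulation of alkenyl and heteroaryl alkoxycarbene complexes of zerovalent chromium with terminal alkynes in the presence of Ac2O and Et3N; a 4-oxopyranyl carbene and a 1-alkoxyalkyne are both outside its shown scope. Ring A closes by a six-electron electrocyclisation of the dienylketene, and no stereocentre is formed. The orientation needed, OMe next to the CO-derived carbon, is the one favoured both by the rule that the substituted carbon of a terminal alkyne ends up beside the new phenol and by the polarity of the ynol ether. Only one cyclisation site exists, because the other neighbour of the carbene-bearing carbon is the ring carbonyl, and the moderate temperature in THF is chosen so that CO insertion outruns arrest at the oxygen-stabilised vinylcarbene or a second alkyne insertion. Since all other oxygens are ethers, the in situ acetylation marks C8–O alone.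

**Step 10**
Reactants: 20 3,5-bis(benzyloxy)-2-[3,4-bis(benzyloxy)phenyl]-7-methoxy-4-oxo-4H-chromen-8-yl acetate
Product: 21 gossypetin 7-methyl ether 8-acetate (2-(3,4-dihydroxyphenyl)-3,5-dihydroxy-7-methoxy-4-oxo-4H-chromen-8-yl acetate)
Conditions: H2 (1 atm), 10% Pd/C, EtOAc–THF, rt
Reagents that add atoms: none
Why: Catalytic hydrogenolysis cleaves the four benzyl ethers (aryl and enol) while the aryl acetate, the aryl methyl ether and the pyranone are inert, and the aprotic solvent excludes transesterification of the 8-acetate.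

**Compound list**
1 | methyl 4-(benzyloxy)-3-oxobutanoate | COC(=O)CC(=O)COCc1ccccc1 | starting material
2 | N,N-dimethylformamide dimethyl acetal | COC(OC)N(C)C | starting material
3 | methyl 4-(benzyloxy)-2-[(dimethylamino)methylidene]-3-oxobutanoate (alkene geometry not defined) | COC(=O)C(=CN(C)C)C(=O)COCc1ccccc1 | intermediate
4 | 3,4-bis(benzyloxy)benzoic acid | OC(=O)c1ccc(OCc2ccccc2)c(OCc2ccccc2)c1 | starting material
5 | 3,4-bis(benzyloxy)benzoyl chloride | O=C(Cl)c1ccc(OCc2ccccc2)c(OCc2ccccc2)c1 | intermediate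
6 | methyl 4-(benzyloxy)-5-[3,4-bis(benzyloxy)phenyl]-2-[(dimethylamino)methylidene]-3,5-dioxopentanoate (racemic, enolisable; lithium enolate until the acid quench) | COC(=O)C(=CN(C)C)C(=O)C(OCc1ccccc1)C(=O)c1ccc(OCc2ccccc2)c(OCc2ccccc2)c1 | intermediate
7 | methyl 5-(benzyloxy)-6-[3,4-bis(benzyloxy)phenyl]-4-oxo-4H-pyran-3-carboxylate | COC(=O)c1coc(-c2ccc(OCc3ccccc3)c(OCc3ccccc3)c2)c(OCc2ccccc2)c1=O | intermediate
8 | 5-(benzyloxy)-6-[3,4-bis(benzyloxy)phenyl]-4-oxo-4H-pyran-3-carboxylic acid | OC(=O)c1coc(-c2ccc(OCc3ccccc3)c(OCc3ccccc3)c2)c(OCc2ccccc2)c1=O | intermediate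
9 | 5-(benzyloxy)-6-[3,4-bis(benzyloxy)phenyl]-4-oxo-4H-pyran-3-carbonyl chloride | O=C(Cl)c1coc(-c2ccc(OCc3ccccc3)c(OCc3ccccc3)c2)c(OCc2ccccc2)c1=O | intermediate
10 | chromium hexacarbonyl, Cr(CO)6 | O=C=[Cr](=C=O)(=C=O)(=C=O)(=C=O)=C=O | starting material
11 | disodium pentacarbonylchromate, Na2Cr(CO)5 | [Na+].[Na+].O=C=[Cr-2](=C=O)(=C=O)(=C=O)=C=O | intermediate
12 | sodium pentacarbonyl{[5-(benzyloxy)-6-[3,4-bis(benzyloxy)phenyl]-4-oxo-4H-pyran-3-yl]carbonyl}chromate | [Na+].[O-]C(=[Cr](=C=O)(=C=O)(=C=O)(=C=O)=C=O)c1coc(-c2ccc(OCc3ccccc3)c(OCc3ccccc3)c2)c(OCc2ccccc2)c1=O | intermediate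
13 | tetramethylammonium pentacarbonyl{[5-(benzyloxy)-6-[3,4-bis(benzyloxy)phenyl]-4-oxo-4H-pyran-3-yl]carbonyl}chromate | C[N+](C)(C)C.[O-]C(=[Cr](=C=O)(=C=O)(=C=O)(=C=O)=C=O)c1coc(-c2ccc(OCc3ccccc3)c(OCc3ccccc3)c2)c(OCc2ccccc2)c1=O | intermediate
14 | pentacarbonyl{(acetyloxy)[5-(benzyloxy)-6-[3,4-bis(benzyloxy)phenyl]-4-oxo-4H-pyran-3-yl]methylidene}chromium | CC(=O)OC(=[Cr](=C=O)(=C=O)(=C=O)(=C=O)=C=O)c1coc(-c2ccc(OCc3ccccc3)c(OCc3ccccc3)c2)c(OCc2ccccc2)c1=O | intermediate
15 | pentacarbonyl{(benzyloxy)[5-(benzyloxy)-6-[3,4-bis(benzyloxy)phenyl]-4-oxo-4H-pyran-3-yl]methylidene}chromium | O=C=[Cr](=C=O)(=C=O)(=C=O)(=C=O)=C(OCc1ccccc1)c1coc(-c2ccc(OCc3ccccc3)c(OCc3ccccc3)c2)c(OCc2ccccc2)c1=O | intermediate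
16 | chloroacetaldehyde dimethyl acetal (2-chloro-1,1-dimethoxyethane) | COC(CCl)OC | starting material
17 | sodium methoxyacetylide | [Na+].[C-]#COC | intermediate
18 | methoxyacetylene | COC#C | intermediate
19 | 3,5-bis(benzyloxy)-2-[3,4-bis(benzyloxy)phenyl]-8-hydroxy-7-methoxy-4H-chromen-4-one | COc1cc(OCc2ccccc2)c2c(=O)c(OCc3ccccc3)c(-c3ccc(OCc4ccccc4)c(OCc4ccccc4)c3)oc2c1O | intermediate
20 | 3,5-bis(benzyloxy)-2-[3,4-bis(benzyloxy)phenyl]-7-methoxy-4-oxo-4H-chromen-8-yl acetate | COc1cc(OCc2ccccc2)c2c(=O)c(OCc3ccccc3)c(-c3ccc(OCc4ccccc4)c(OCc4ccccc4)c3)oc2c1OC(C)=O | intermediate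
21 | gossypetin 7-methyl ether 8-acetate (2-(3,4-dihydroxyphenyl)-3,5-dihydroxy-7-methoxy-4-oxo-4H-chromen-8-yl acetate) | COc1cc(O)c2c(=O)c(O)c(-c3ccc(O)c(O)c3)oc2c1OC(C)=O | target

**Step count**
Total: 10 steps. Longest linear sequence: 8 steps (1, 3, 4, 5, 6, 7, 9, 10); steps 2 and 8 are side branches.

**Steps most likely to fail**

Step 9. The insertion could stop at the methoxy-stabilised vinylcarbene without taking up CO, the electron-rich alkyne could insert twice or oligomerise, or closure could take the five-membered course without CO. The fallback uses only known flavonol chemistry, sets out from 5 and comes back at 21. Phloroglucinol and benzyloxyacetonitrile are joined by Houben–Hoesch acylation (ZnCl2, HCl, Et2O) to 2-(benzyloxy)-1-(2,4,6-trihydroxyphenyl)ethan-1-iminium chloride F1, which hot water hydrolyses to 2-(benzyloxy)-1-(2,4,6-trihydroxyphenyl)ethan-1-one F2. Its polyanion (LiN(SiMe3)2, THF, −78 °C) is C-acylated with 5 to 2-(benzyloxy)-1-[3,4-bis(benzyloxy)phenyl]-3-(2,4,6-trihydroxyphenyl)propane-1,3-dione F3, and AcOH with a trace of H2SO4 cyclodehydrates this to 3-(benzyloxy)-2-[3,4-bis(benzyloxy)phenyl]-5,7-dihydroxy-4H-chromen-4-one F4. MeI and K2CO3 methylate the non-chelated 7-OH to 3-(benzyloxy)-2-[3,4-bis(benzyloxy)phenyl]-5-hydroxy-7-methoxy-4H-chromen-4-one F5. Elbs persulfate oxidation (K2S2O8, aq. KOH, pyridine) attacks para to the 5-OH and gives potassium 3-(benzyloxy)-2-[3,4-bis(benzyloxy)phenyl]-5-hydroxy-7-methoxy-4-oxo-4H-chromen-8-yl sulfate F6, which dilute HCl hydrolyses to 3-(benzyloxy)-2-[3,4-bis(benzyloxy)phenyl]-5,8-dihydroxy-7-methoxy-4H-chromen-4-one F7. Ac2O (1 equiv) in pyridine at 0 °C should acetylate the free 8-OH and not the chelated 5-OH, giving 3-(benzyloxy)-2-[3,4-bis(benzyloxy)phenyl]-5-hydroxy-7-methoxy-4-oxo-4H-chromen-8-yl acetate F8, and hydrogenolysis (H2, Pd/C, EtOAc–THF) then gives 21.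

Step 6. The strongly reducing, soft chromate dianion could transfer an electron to the pyranone or add in conjugate fashion at the ring CH next to oxygen instead of substituting at the acyl chloride. The fallback sets out from 8 and comes back at 13. Iododecarboxylation of 8 with N-iodosuccinimide (ipso-iodination at the carboxyl-bearing carbon, then loss of CO2) should give 3-(benzyloxy)-2-[3,4-bis(benzyloxy)phenyl]-5-iodo-4H-pyran-4-one F9. Iodine–lithium exchange with t-BuLi (2 equiv) in THF–Et2O at −100 °C gives [5-(benzyloxy)-6-[3,4-bis(benzyloxy)phenyl]-4-oxo-4H-pyran-3-yl]lithium F10. This is trapped at once with Cr(CO)6 predissolved in THF, the classical addition of an organolithium to a metal carbonyl, to give lithium pentacarbonyl{[5-(benzyloxy)-6-[3,4-bis(benzyloxy)phenyl]-4-oxo-4H-pyran-3-yl]carbonyl}chromate F11, and cation exchange with Me4NBr returns 13.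

Step 4. The tin-bound hydroxide could add at the ring CH next to oxygen and open the pyranone, or hydrolysis could stall at the chelated ester. The fallback sets out from 7 and comes back at 8, and it cleaves the O–CH3 bond instead of the acyl–oxygen bond. LiI in refluxing EtOAc dealkylates the ester by SN2 attack of iodide on the methyl group, with lithium held between the ring carbonyl and the carboxylate, to give lithium 5-(benzyloxy)-6-[3,4-bis(benzyloxy)phenyl]-4-oxo-4H-pyran-3-carboxylate F12. Cold dilute HCl then liberates 8, and no oxygen nucleophile meets the pyranone.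

**Further compounds**
F1 | step 9 | 2-(benzyloxy)-1-(2,4,6-trihydroxyphenyl)ethan-1-iminium chloride | [NH2+]=C(COCc1ccccc1)c1c(O)cc(O)cc1O.[Cl-]
F2 | step 9 | 2-(benzyloxy)-1-(2,4,6-trihydroxyphenyl)ethan-1-one | O=C(COCc1ccccc1)c1c(O)cc(O)cc1O
F3 | step 9 | 2-(benzyloxy)-1-[3,4-bis(benzyloxy)phenyl]-3-(2,4,6-trihydroxyphenyl)propane-1,3-dione (racemic, enolisable) | O=C(c1ccc(OCc2ccccc2)c(OCc2ccccc2)c1)C(OCc1ccccc1)C(=O)c1c(O)cc(O)cc1O
F4 | step 9 | 3-(benzyloxy)-2-[3,4-bis(benzyloxy)phenyl]-5,7-dihydroxy-4H-chromen-4-one | Oc1cc(O)c2c(=O)c(OCc3ccccc3)c(-c3ccc(OCc4ccccc4)c(OCc4ccccc4)c3)oc2c1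
F5 | step 9 | 3-(benzyloxy)-2-[3,4-bis(benzyloxy)phenyl]-5-hydroxy-7-methoxy-4H-chromen-4-one | COc1cc(O)c2c(=O)c(OCc3ccccc3)c(-c3ccc(OCc4ccccc4)c(OCc4ccccc4)c3)oc2c1
F6 | step 9 | potassium 3-(benzyloxy)-2-[3,4-bis(benzyloxy)phenyl]-5-hydroxy-7-methoxy-4-oxo-4H-chromen-8-yl sulfate | COc1cc(O)c2c(=O)c(OCc3ccccc3)c(-c3ccc(OCc4ccccc4)c(OCc4ccccc4)c3)oc2c1OS(=O)(=O)[O-].[K+]
F7 | step 9 | 3-(benzyloxy)-2-[3,4-bis(benzyloxy)phenyl]-5,8-dihydroxy-7-methoxy-4H-chromen-4-one | COc1cc(O)c2c(=O)c(OCc3ccccc3)c(-c3ccc(OCc4ccccc4)c(OCc4ccccc4)c3)oc2c1O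
F8 | step 9 | 3-(benzyloxy)-2-[3,4-bis(benzyloxy)phenyl]-5-hydroxy-7-methoxy-4-oxo-4H-chromen-8-yl acetate | COc1cc(O)c2c(=O)c(OCc3ccccc3)c(-c3ccc(OCc4ccccc4)c(OCc4ccccc4)c3)oc2c1OC(C)=O
F9 | step 6 | 3-(benzyloxy)-2-[3,4-bis(benzyloxy)phenyl]-5-iodo-4H-pyran-4-one | O=c1c(I)coc(-c2ccc(OCc3ccccc3)c(OCc3ccccc3)c2)c1OCc1ccccc1
F10 | step 6 | [5-(benzyloxy)-6-[3,4-bis(benzyloxy)phenyl]-4-oxo-4H-pyran-3-yl]lithium | [Li]c1coc(-c2ccc(OCc3ccccc3)c(OCc3ccccc3)c2)c(OCc2ccccc2)c1=O
F11 | step 6 | lithium pentacarbonyl{[5-(benzyloxy)-6-[3,4-bis(benzyloxy)phenyl]-4-oxo-4H-pyran-3-yl]carbonyl}chromate | [Li+].[O-]C(=[Cr](=C=O)(=C=O)(=C=O)(=C=O)=C=O)c1coc(-c2ccc(OCc3ccccc3)c(OCc3ccccc3)c2)c(OCc2ccccc2)c1=O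
F12 | step 4 | lithium 5-(benzyloxy)-6-[3,4-bis(benzyloxy)phenyl]-4-oxo-4H-pyran-3-carboxylate | [Li+].[O-]C(=O)c1coc(-c2ccc(OCc3ccccc3)c(OCc3ccccc3)c2)c(OCc2ccccc2)c1=O
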